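**Retrosynthetic overview**

1. Numbering: phthalide numbers for the half that keeps the unsaturated lactone (C1, C3, C3a, C4–C7, C7a; cyclohexene ring A), primed numbers for the half with the saturated lactone (cyclohexene ring C = C3a'–C4'–C5'–C6'=C7'–C7a'); cyclobutane ring B = C6–C7–C3a'–C7a'. The target is (3Z,3'E,6S,7R,3a'S,7a'R).
2. Last disconnections: the (Z)-butylidene butenolide on ring A (carbonylative enolate trapping of a C7a enol triflate), and before it the (E)-butylidene of the saturated lactone (anti iodolactonisation of a C3a'-ethynyl C7a'-acid, then Negishi coupling), so that the more hindered E alkene is made under kinetic control.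
3. Ring C is cut at C5'–C6': its alkene comes from a cyclohexenone (C5'=C6'–C7'=O) by reductive transposition, and the enone from an aldol condensation between a methyl ketone on C7a' and an aldehyde two carbons from C3a'.
4. Enabling feature: C5' is at the aldehyde level, so before ring C exists it can be a mixed acetal tying the butenolide to the oxygen on C7a of (R)-cyclohex-2-en-1-ol (ring A). This six-membered tether ring fixes the regiochemistry and all four cyclobutane stereocentres in an intramolecular [2+2] photocycloaddition, and leaves the acetyl group and the C4'–C5' arm cis on adjacent carbons of ring B, on the face of ring A.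
5. Order of rings: ring A (bought) → butenolide → ring B with the tether ring, then ring C, in one flask (key step) → (E)-ylidene of the saturated lactone → unsaturated lactone.

Key step: step 6

Assumption: (R)-cyclohex-2-en-1-ol is taken as a commercial, enantiopure starting material; the epimers at the two acetal carbons (C3' and C5') are carried as mixtures because both centres are destroyed later.

**Route**

Step 1
Reactants: 1 mucobromic acid
Product: 2 3,4-dibromo-5-methoxyfuran-2(5H)-one
Conditions: MeOH, H2SO4 (cat.), reflux
Reagents that add atoms: methanol CO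
Why: Acid-catalysed pseudo-ester (cyclic acylal) formation from the lactol; the acetal carbon (later C3') is formed racemic and becomes an sp carbon in step 11.

Step 2
Reactants: 2 3,4-dibromo-5-methoxyfuran-2(5H)-one; 3 (E)-2-(2-ethoxyvinyl)-4,4,5,5-tetramethyl-1,3,2-dioxaborolane
Product: 4 3-bromo-4-[(E)-2-ethoxyvinyl]-5-methoxyfuran-2(5H)-one
Conditions: PdCl2(MeCN)2 (5 mol%), AsPh3 (20 mol%), Ag2O, THF, 65 °C
Reagents that add atoms: none
Why: Suzuki–Miyaura coupling, which should be site-selective for the more electrophilic β-bromide (C4) of a 3,4-dibromofuranone; no stereocentre is formed.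

Step 3
Reactants: 4 3-bromo-4-[(E)-2-ethoxyvinyl]-5-methoxyfuran-2(5H)-one
Product: 5 3-bromo-4-(2,2-dimethoxyethyl)-5-methoxyfuran-2(5H)-one
Conditions: MeOH, TsOH·H2O (cat.), 50 °C
Reagents that add atoms: methanol CO
Why: Acid-catalysed addition of methanol to the enol ether followed by transacetalisation in methanol as solvent gives the dimethyl acetal (C5' at the aldehyde level).

Step 4
Reactants: 5 3-bromo-4-(2,2-dimethoxyethyl)-5-methoxyfuran-2(5H)-one; 6 (R)-cyclohex-2-en-1-ol
Product: 7 3-bromo-4-{2-[(1R)-cyclohex-2-en-1-yloxy]-2-methoxyethyl}-5-methoxyfuran-2(5H)-one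
Conditions: TESOTf, 2,4,6-collidine, CH2Cl2, 0 °C; then 6
Reagents that add atoms: none
Why: Mixed-acetal synthesis through a collidinium salt: only the dialkyl acetal is ionised (the acylal is less basic) and the oxygen of 6 displaces the pyridinium group, so the carbinol centre of 6 is untouched and the new acetal carbon (C5') is an inconsequential epimer mixture.

Step 5
Reactants: 7 bromo butenolide carrying the cyclohexenyl mixed acetal
Product: 9 3-acetyl butenolide carrying the cyclohexenyl mixed acetal, via enol ether 8 (not isolated)
Conditions: Bu3Sn(C(OEt)=CH2), Pd(PPh3)4 (5 mol%), CuI (10 mol%), toluene, 90 °C; then 0.5 M HCl, THF, 0 °C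
Reagents that add atoms: tributyl(1-ethoxyvinyl)stannane CCCC[Sn](CCCC)(CCCC)C(=C)OCC; water O
Why: Stille coupling of the α-bromide with an acetyl anion equivalent, then hydrolysis of the 1-ethoxyvinyl group, which is protonated far faster than the mixed acetal ionises; the acetyl group is introduced last because an acetyl group cis to a free C5' electrophile on the butenolide would aromatise by aldol condensation.

Step 6
Reactants: 9 3-acetyl butenolide carrying the cyclohexenyl mixed acetal
Product: 12 hydroxy enone with rings A B and C, via photoadduct 10 (not isolated), via lactol 11 (not isolated)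
Conditions: hν (350 nm), degassed MeCN (5 mM), 25 °C; then TsOH·H2O (0.2 equiv), H2O, 40 °C; then toluene, 80 °C (water removed)
Reagents that add atoms: none
Why: Excitation of the 3-acylbutenolide gives a triplet that adds to the tethered cyclohexene (intramolecular enone–alkene [2+2] photocycloaddition, the reaction type known for 2(5H)-furanones carrying an alkene on a chain at C4): C3a' bonds to C7 in a 6-exo-trig closure that forms the tetrahydropyran tether ring, and the 1,4-diradical (C6, C7a') collapses to cyclobutane ring B. Acid then hydrolyses the cyclic methyl acetal to lactol 11, the enol of the methyl ketone (C6') attacks the aldehyde form (C5') and water is lost: an acid-catalysed intramolecular aldol condensation [6-(enolendo)-exo-trig] that closes ring C through the C5'–C6' bond and in the same event opens the temporary ring and frees the C7a hydroxyl. Stereocontrol: the (R)-carbinol carbon of ring A delivers the butenolide to the alkene face cis to its oxygen (sets C6 and C7), the tether ring can only be cis-fused to the new C7–C3a' bond, which puts C4' on the face of ring A and C3' on the other face (sets C3a'), and the cis-fused lactone then places the acetyl group on the ring-A face (sets C7a'). The step needs regioselectivity (C7–C3a' and C6–C7a', not the reverse) and the syn placing of ring A and the future ring C, which an intermolecular cycloaddition with a preformed six-membered ring would not be expected to give; the four-atom tether (straight closure, first bond through a six-membered ring) secures both. In the aldol stage only the six-membered ring can form, because the lactone and pseudo-ester carbons carry no α-hydrogen and the aldehyde enol could only close a four-membered ring. The enone carbonyl (C7') is placed so that steps 7 and 8 remove it while moving the double bond to C6'=C7'.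

Step 7
Reactants: 12 hydroxy enone
Product: 13 tosylhydrazone of the enone
Conditions: TsNHNH2, MeOH, 45 °C
Reagents that add atoms: 4-methylbenzenesulfonohydrazide Cc1ccc(cc1)S(=O)(=O)NN
Why: Tosylhydrazone condensation at the enone carbonyl; any material that has re-added the C7a hydroxyl to the enone (oxa-Michael) is in acid-catalysed equilibrium with 12 and should be drawn into the same conjugated hydrazone.

Step 8
Reactants: 13 tosylhydrazone of the enone
Product: 15 ring-C cyclohexene alcohol, via allylic diazene 14 (not isolated)
Conditions: catecholborane, CHCl3, 0 °C; then NaOAc·3H2O, 60 °C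
Reagents that add atoms: none
Why: Alkene-transposing reduction of an α,β-unsaturated tosylhydrazone (Kabalka reduction): hydride adds to C=N, acetate triggers loss of sulfinate, and the allylic diazene loses N2 by a retro-ene hydrogen shift to C5', which moves the double bond to C6'=C7' without touching a stereocentre.

Step 9
Reactants: 15 ring-C cyclohexene alcohol
Product: 16 ring-A ketone
Conditions: Dess–Martin periodinane, NaHCO3, CH2Cl2, 25 °C
Reagents that add atoms: none
Why: Dess–Martin oxidation of the secondary alcohol, done before the lactol is unmasked (a lactol would be oxidised as well); the carbinol centre that carried the absolute stereochemical information is erased here.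

Step 10
Reactants: 16 ring-A ketone
Product: 17 lactol (5-hydroxy lactone)
Conditions: 2 M HCl, THF/H2O, 45 °C
Reagents that add atoms: water O
Why: Acid hydrolysis of the methyl pseudo-ester (acylal) to the lactol, the masked aldehyde–acid.

Step 11
Reactants: 17 lactol
Product: 18 C3a'-ethynyl C7a'-carboxylic acid
Conditions: dimethyl (1-diazo-2-oxopropyl)phosphonate, K2CO3, MeOH, 0 to 25 °C; then cold aqueous citric acid
Reagents that add atoms: dimethyl (1-diazo-2-oxopropyl)phosphonate CC(=O)C(=[N+]=[N-])P(=O)(OC)OC
Why: Ohira–Bestmann (Seyferth–Gilbert) homologation of the ring-opened, non-enolisable aldehyde to the terminal alkyne while the acid is a carboxylate; the epimerisable C7 next to the ketone can only remain cis-fused.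

Step 12
Reactants: 18 alkynoic acid
Product: 19 (E)-iodomethylene lactone
Conditions: N-iodosuccinimide, NaHCO3, MeCN, 0 °C, dark
Reagents that add atoms: N-iodosuccinimide O=C1CCC(=O)N1I
Why: Iodolactonisation in the 5-exo-dig mode with anti addition of carboxylate and iodine across the alkyne, which sets the (E)-iodomethylene geometry (O and I trans); the ring-C alkene would need a 4-exo or 5-endo closure and should not compete.

Step 13
Reactants: 19 (E)-iodomethylene lactone
Product: 20 (E)-butylidene lactone ketone
Conditions: n-PrZnBr, PdCl2(dppf) (5 mol%), THF, 25 °C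
Reagents that add atoms: propylzinc bromide CCC[Zn]Br
Why: Negishi sp2–sp3 coupling with retention of configuration at the vinyl iodide, which places the propyl group trans to the ring oxygen, the (E)-butylidene of the target.

Step 14
Reactants: 20 (E)-butylidene lactone ketone
Product: 21 C3a-pentanoyl β-diketone
Conditions: MgBr2·OEt2, i-Pr2NEt, 1-pentanoylbenzotriazole, CH2Cl2, 25 °C
Reagents that add atoms: 1-(1H-benzotriazol-1-yl)pentan-1-one CCCCC(=O)n1nnc2ccccc12
Why: C-acylation of the ketone by soft enolisation (magnesium enolate, acylbenzotriazole) at the less hindered α-methylene C3a and not at the ring-fusion methine C7; the product is an enolised β-diketone, so no defined stereocentre arises.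

Step 15
Reactants: 21 β-diketone
Product: 22 C7a enol triflate
Conditions: Tf2O, Et3N, CH2Cl2, −78 °C
Reagents that add atoms: trifluoromethanesulfonic anhydride O=S(=O)(OS(=O)(=O)C(F)(F)F)C(F)(F)F
Why: O-triflation of the endocyclic enol of the 2-acylcyclohexanone (enol triflate formation), which fixes the tetrasubstituted C7a=C3a double bond.

Step 16
Reactants: 22 enol triflate
Product: 23 target CNP0371639.1
Conditions: Pd(PPh3)4 (5 mol%), CO (1 atm), Et3N, MeCN, 60 °C
Reagents that add atoms: carbon monoxide [C-]#[O+]
Why: Palladium-catalysed carbonylative lactonisation: oxidative addition to the enol triflate, CO insertion and capture of the acylpalladium by the enolate oxygen of the pentanoyl group should give the γ-ylidenebutenolide with the Z geometry (propyl anti to C3a), the thermodynamically favoured isomer.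

**Compound list**

1 | mucobromic acid (3,4-dibromo-5-hydroxyfuran-2(5H)-one, racemic lactol) | OC1OC(=O)C(Br)=C1Br | starting material
2 | 3,4-dibromo-5-methoxyfuran-2(5H)-one (racemic) | COC1OC(=O)C(Br)=C1Br | intermediate
3 | (E)-2-(2-ethoxyvinyl)-4,4,5,5-tetramethyl-1,3,2-dioxaborolane | CCO/C=C/B1OC(C)(C)C(C)(C)O1 | starting material
4 | 3-bromo-4-[(E)-2-ethoxyvinyl]-5-methoxyfuran-2(5H)-one | CCO/C=C/C1=C(Br)C(=O)OC1OC | intermediate
5 | 3-bromo-4-(2,2-dimethoxyethyl)-5-methoxyfuran-2(5H)-one | COC(CC1=C(Br)C(=O)OC1OC)OC | intermediate
6 | (R)-cyclohex-2-en-1-ol | O[C@@H]1CCCC=C1 | starting material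
7 | 3-bromo-4-{2-[(1R)-cyclohex-2-en-1-yloxy]-2-methoxyethyl}-5-methoxyfuran-2(5H)-one (epimers at both acetal carbons) | COC(CC1=C(Br)C(=O)OC1OC)O[C@@H]1CCCC=C1 | intermediate
8 | 3-(1-ethoxyvinyl) analogue of 7 | CCOC(=C)C1=C(CC(OC)O[C@@H]2CCCC=C2)C(OC)OC1=O | intermediate (not isolated)
9 | 3-acetyl-4-{2-[(1R)-cyclohex-2-en-1-yloxy]-2-methoxyethyl}-5-methoxyfuran-2(5H)-one | CC(=O)C1=C(CC(OC)O[C@@H]2CCCC=C2)C(OC)OC1=O | intermediate
10 | photoadduct: cyclobutane ring B cis-fused to cyclohexane ring A, to the 2-methoxytetrahydropyran tether ring (C7–C7a–O–C5'–C4'–C3a') and to the 5-methoxy-γ-lactone; acetyl on C7a' and C4' on the ring-A face, lactone on the other face; C7a (R) | O4[C@@H]2CCC[C@H]1[C@@H]2[C@@]3(CC4OC)[C@]1(C(C)=O)C(=O)OC3OC | intermediate (not isolated)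
11 | lactol of 10 (tetrahydropyran-2-ol in place of the methyl acetal) | O4[C@@H]2CCC[C@H]1[C@@H]2[C@@]3(CC4O)[C@]1(C(C)=O)C(=O)OC3OC | intermediate (not isolated)
12 | hydroxy enone: ring C as cyclohex-2-enone (C5'=C6'–C7'=O) cis-fused to ring B on the ring-A face, (R)-hydroxyl on C7a, 5-methoxy-γ-lactone on the opposite face | O[C@@H]2CCC[C@H]1[C@@H]2[C@@]23CC=CC(=O)[C@@]12C(=O)OC3OC | intermediate
13 | tosylhydrazone of 12 at C7' | O[C@@H]2CCC[C@H]1[C@@H]2[C@@]23CC=CC(=NNS(=O)(=O)c4ccc(C)cc4)[C@@]12C(=O)OC3OC | intermediate
14 | allylic diazene (N=NH on C7', C5'=C6') | O[C@@H]2CCC[C@H]1[C@@H]2[C@@]23CC=CC(N=N)[C@@]12C(=O)OC3OC | intermediate (not isolated)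
15 | alcohol with ring C as in the target (C6'=C7'), (R)-hydroxyl on C7a, 5-methoxy-γ-lactone | O[C@@H]2CCC[C@H]1[C@@H]2[C@@]23CCC=C[C@@]12C(=O)OC3OC | intermediate
16 | ring-A ketone (C7a=O) of 15 | O=C2CCC[C@H]1[C@@H]2[C@@]23CCC=C[C@@]12C(=O)OC3OC | intermediate
17 | lactol (5-hydroxy-γ-lactone) of 16 | O=C2CCC[C@H]1[C@@H]2[C@@]23CCC=C[C@@]12C(=O)OC3O | intermediate
18 | keto acid with ethynyl on C3a' and carboxylic acid on C7a' (cis, on the face opposite to ring A) | O=C2CCC[C@H]1[C@@H]2[C@@]2(C#C)CCC=C[C@@]12C(=O)O | intermediate
19 | (E)-iodomethylene γ-lactone ketone | O=C2CCC[C@H]1[C@@H]2[C@@]23CCC=C[C@@]12C(=O)O/C3=C/I | intermediate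
20 | (E)-butylidene γ-lactone ketone | O=C2CCC[C@H]1[C@@H]2[C@@]23CCC=C[C@@]12C(=O)O/C3=C/CCC | intermediate
21 | C3a-pentanoyl derivative of 20 (β-diketone, enolised) | O=C2C(C(=O)CCCC)CC[C@H]1[C@@H]2[C@@]23CCC=C[C@@]12C(=O)O/C3=C/CCC | intermediate
22 | C7a enol triflate of 21 (C7a=C3a, pentanoyl on C3a) | FC(F)(F)S(=O)(=O)OC2=C(C(=O)CCCC)CC[C@H]1[C@@H]2[C@@]23CCC=C[C@@]12C(=O)O/C3=C/CCC | intermediate
23 | CNP0371639.1, (3Z,3'E,6S,7R,3a'S,7a'R) ligustilide dimer joined C6–C7a' and C7–C3a' | CCC/C=C1\OC(=O)C2=C1CC[C@H]1[C@@H]2[C@@]23CCC=C[C@@]12C(=O)O/C3=C/CCC | target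

**Step count and risks**

Total steps: 16. Longest linear sequence: 16 (from 1; alcohol 6 enters in step 4).

Step 6 (key step). The excited acetyl group may abstract hydrogen (photoenolisation from C4' or C3', or attack on the acetal and allylic C–H bonds) faster than the alkene is captured, so that the cyclobutane does not form. The fallback introduces the acetyl group after the photoreaction. It sets out from 7: hydrodebromination (Bu3SnH, Pd(PPh3)4) should give the 3-unsubstituted butenolide F1, and acetone-sensitised irradiation (300 nm) the photoadduct lacking the acetyl group F2, under the same tether control. Deprotonation at C7a' (LiN(i-Pr)2, THF, −78 °C) and addition of acetaldehyde should give the aldol F3, since the only open position on the ring-fusion enolate is the one on the ring-A face. Dess–Martin oxidation then gives 10, which re-enters step 6 at the acid stage.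

Step 15. Sulfonylation may take place on the side-chain enol oxygen or on carbon, giving the wrong vinyl triflate for the carbonylation. The fallback makes a regiodefined triflate by reductive trapping and closes the lactone onto an alkyne. It sets out from 20: IBX dehydrogenation should give the ring-A enone F8, α-iodination (I2, pyridine, dark) the iodoenone F9, and Sonogashira coupling with pent-1-yne (PdCl2(PPh3)2, CuI, Et3N) the alkynyl enone F10. Conjugate reduction with LiBH(s-Bu)3 and trapping of the enolate with N-phenyltriflimide gives the vinyl triflate F11, and hydroxycarbonylation (Pd(OAc)2, dppf, CO, H2O, Et3N) the enynoic acid F12. AgNO3-catalysed 5-exo-dig cyclisation of F12 gives 23 with the Z geometry.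

Step 8. Hydride may add in the conjugate sense, or the hindered hydrazone next to the quaternary C7a' may not form or reduce cleanly, so that the transposed alkene is not obtained. The fallback makes the alkene without transposition. It sets out from 12: conjugate reduction with [(Ph3P)CuH]6 should give the saturated ketone F4 and silylation (TESOTf, 2,6-lutidine) the silyl ether F5. KN(SiMe3)2 and N-(5-chloropyridin-2-yl)triflimide give the enol triflate F6, since only C6' carries α-hydrogen. Reduction (Pd(OAc)2, PPh3, Bu3N, HCO2H) gives the silyl-protected alkene F7, and HF·pyridine returns 15.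

**Further compounds**

F1 | step 6 | 4-{2-[(1R)-cyclohex-2-en-1-yloxy]-2-methoxyethyl}-5-methoxyfuran-2(5H)-one | COC(CC1=CC(=O)OC1OC)O[C@@H]1CCCC=C1
F2 | step 6 | photoadduct lacking the acetyl group (H on C7a') | O4[C@@H]2CCC[C@H]1[C@@H]2[C@@]3(CC4OC)[C@@H]1C(=O)OC3OC
F3 | step 6 | 1-hydroxyethyl photoadduct (aldol at C7a') | O4[C@@H]2CCC[C@H]1[C@@H]2[C@@]3(CC4OC)[C@]1(C(C)O)C(=O)OC3OC
F4 | step 8 | saturated ring-C ketone (C7'=O) with C7a hydroxyl | O[C@@H]2CCC[C@H]1[C@@H]2[C@@]23CCCC(=O)[C@@]12C(=O)OC3OC
F5 | step 8 | triethylsilyl ether of F4 | CC[Si](CC)(CC)O[C@@H]2CCC[C@H]1[C@@H]2[C@@]23CCCC(=O)[C@@]12C(=O)OC3OC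
F6 | step 8 | C7' enol triflate (C6'=C7') of F5 | CC[Si](CC)(CC)O[C@@H]2CCC[C@H]1[C@@H]2[C@@]23CCC=C(OS(=O)(=O)C(F)(F)F)[C@@]12C(=O)OC3OC
F7 | step 8 | triethylsilyl ether of 15 | CC[Si](CC)(CC)O[C@@H]2CCC[C@H]1[C@@H]2[C@@]23CCC=C[C@@]12C(=O)OC3OC
F8 | step 15 | ring-A enone (C7a=O, C3a=C4) | O=C2C=CC[C@H]1[C@@H]2[C@@]23CCC=C[C@@]12C(=O)O/C3=C/CCC
F9 | step 15 | C3a-iodo enone | O=C2C(I)=CC[C@H]1[C@@H]2[C@@]23CCC=C[C@@]12C(=O)O/C3=C/CCC
F10 | step 15 | C3a-(pent-1-ynyl) enone | O=C2C(C#CCCC)=CC[C@H]1[C@@H]2[C@@]23CCC=C[C@@]12C(=O)O/C3=C/CCC
F11 | step 15 | C7a vinyl triflate with pent-1-ynyl on C3a | FC(F)(F)S(=O)(=O)OC2=C(C#CCCC)CC[C@H]1[C@@H]2[C@@]23CCC=C[C@@]12C(=O)O/C3=C/CCC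
F12 | step 15 | C7a carboxylic acid with pent-1-ynyl on C3a | OC(=O)C2=C(C#CCCC)CC[C@H]1[C@@H]2[C@@]23CCC=C[C@@]12C(=O)O/C3=C/CCC
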